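**Plan**

1. Retrosynthetic cuts: last, the C–C bond between C2 of the pyranone ring (ring C) and C1' of ring B. In the benzodioxane half: the benzylic O1–C2 bond, the C2–syringyl bond and the aryl ether bond O4–C3.
2. Forward order: O4–C3 by Mitsunobu etherification of o-vanillin; Dakin oxidation turns CHO into O1 and gives a lactone, which is reduced to the lactol; syringyl Grignard addition; acid closure of the dioxane ring (the only ring made). The finished benzodioxane is then joined to the intact chromone (rings A and C), and one desilylation ends the route.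
3. Stereochemistry: C3 of the dioxane comes from methyl L-glycerate through one SN2 inversion. C2 is set trans to it in a stereoconvergent, reversible SN1 ring closure that takes both carbinol epimers to one product.
4. Enabling feature: in benzodioxane 13, C7–H (the future C1' of ring B) is the only aromatic C–H without an ortho substituent, since it lies between C6–H and C8–H. Both syringyl C–H bonds lie between an OMe group and the benzylic carbon.
5. In the chromone, C2–H is the β-carbon of the vinylogous ester O1–C2=C3–C4=O. The two halves are therefore joined as plain C–H compounds: iridium borylation picks C7, and an oxidative boron-Heck reaction picks chromone C2, so no halide is carried through the route.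

Key step: step 9

Assumption: the carbinol centre made in step 6 and the anomeric centre of lactol 8 are carried as mixtures, because the first is reset in step 7 and the second is consumed in step 6.

**Route**

Step 1
Reactants: 1 methyl (2S)-2,3-dihydroxypropanoate (methyl L-glycerate)
Product: 2 methyl (2S)-2-hydroxy-3-(triisopropylsilyloxy)propanoate
Conditions: i-Pr3SiCl (1.05 equiv), imidazole, CH2Cl2, 0 °C → rt
Reagents that add atoms: triisopropylsilyl chloride, CC(C)[Si](Cl)(C(C)C)C(C)C
Why: Selective silylation (silyl ether formation): the primary hydroxyl reacts much faster with the bulky silyl chloride than the secondary hydroxyl next to the ester, and the stereocentre is not involved.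

Step 2
Reactants: 2 methyl (2S)-2-hydroxy-3-(triisopropylsilyloxy)propanoate; 3 2-hydroxy-3-methoxybenzaldehyde (o-vanillin)
Product: 4 methyl (2R)-2-(2-formyl-6-methoxyphenoxy)-3-(triisopropylsilyloxy)propanoate
Conditions: PPh3, DIAD, THF, 0 °C → rt
Reagents that add atoms: none
Why: Mitsunobu etherification: the acidic phenol of 3 attacks the oxyphosphonium ion of the α-hydroxy ester in an SN2 sense, so the (S)-carbinol is inverted to the (R)-aryl ether, which is the configuration of C3 of the dioxane ring, and the oxygen that is alkylated is the one next to OMe (the future O4).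

Step 3
Reactants: 4 methyl (2R)-2-(2-formyl-6-methoxyphenoxy)-3-(triisopropylsilyloxy)propanoate
Product: 7 (3R)-5-methoxy-3-[(triisopropylsilyloxy)methyl]-1,4-benzodioxin-2(3H)-one, via aryl formate 5 (not isolated), via phenol ester 6 (not isolated)
Conditions: mCPBA, CH2Cl2, 0 °C → rt; then Et3N (cat.), MeOH, rt; then TsOH·H2O (5 mol %), toluene, 80 °C, 5 Å MS
Reagents that add atoms: mCPBA, OOC(=O)c1cccc(Cl)c1
Why: Dakin-type Baeyer–Villiger oxidation followed by lactonisation: the electron-rich ortho-alkoxyaryl group migrates to the peracid oxygen, the formate is methanolysed under very mild base, and the freed phenol (the future O1) closes the six-membered aryl lactone under acid, conditions that should not enolise the α-aryloxy ester centre.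

Step 4
Reactants: 7 (3R)-5-methoxy-3-[(triisopropylsilyloxy)methyl]-1,4-benzodioxin-2(3H)-one
Product: 8 (3R)-5-methoxy-3-[(triisopropylsilyloxy)methyl]-2,3-dihydro-1,4-benzodioxin-2-ol (lactol, both anomers)
Conditions: i-Bu2AlH (1.1 equiv), CH2Cl2, −78 °C; aq. potassium sodium tartrate
Reagents that add atoms: none
Why: Partial reduction of a lactone with i-Bu2AlH: at −78 °C the aluminium lactolate is stable until work-up, as with dihydrocoumarins, so reduction should stop at the lactol, a masked α-aryloxy aldehyde whose α-centre is kept.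

Step 5
Reactants: 9 4-bromo-2,6-dimethoxyphenol
Product: 10 (4-bromo-2,6-dimethoxyphenoxy)triisopropylsilane
Conditions: i-Pr3SiCl, imidazole, DMF, 50 °C
Reagents that add atoms: triisopropylsilyl chloride, CC(C)[Si](Cl)(C(C)C)C(C)C
Why: Silyl ether formation on the phenol: the triisopropylsilyl group survives Grignard formation and acid, and it carries no aromatic C–H bond that could compete in the later borylation.

Step 6
Reactants: 10 (4-bromo-2,6-dimethoxyphenoxy)triisopropylsilane; 8 (3R)-5-methoxy-3-[(triisopropylsilyloxy)methyl]-2,3-dihydro-1,4-benzodioxin-2-ol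
Product: 12 (2R)-1-[3,5-dimethoxy-4-(triisopropylsilyloxy)phenyl]-2-(2-hydroxy-6-methoxyphenoxy)-3-(triisopropylsilyloxy)propan-1-ol (both C1 epimers), via arylmagnesium bromide 11 (not isolated)
Conditions: 10 (3 equiv), Mg, I2 (cat.), THF, 50 °C; then 8, THF, −20 °C → rt; aq. NH4Cl
Reagents that add atoms: none
Why: Grignard addition to a lactol: one equivalent of 11 deprotonates 8 and opens it to the aldehyde with a magnesium phenoxide, and a second equivalent adds to the aldehyde faster than it enolises it; the new carbinol centre forms without control, which is harmless because step 7 resets it.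

Step 7
Reactants: 12 (2R)-1-[3,5-dimethoxy-4-(triisopropylsilyloxy)phenyl]-2-(2-hydroxy-6-methoxyphenoxy)-3-(triisopropylsilyloxy)propan-1-ol
Product: 13 (2R,3R)-2-[3,5-dimethoxy-4-(triisopropylsilyloxy)phenyl]-5-methoxy-3-[(triisopropylsilyloxy)methyl]-2,3-dihydro-1,4-benzodioxine (trans)
Conditions: TsOH·H2O (10 mol %), CH2Cl2, 4 Å MS, rt
Reagents that add atoms: none
Why: Acid-catalysed SN1 etherification (stereoconvergent ring closure): both carbinol epimers ionise to the same benzylic cation, stabilised by the 4-silyloxy-3,5-dimethoxyphenyl ring, the phenol closes the six-membered dioxane ring, and because closure is reversible under the acid the mixture should drain into the more stable trans isomer, in which the fixed (R)-centre at C3 places the aryl group pseudo-equatorial and so sets C2 as R.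

Step 8
Reactants: 14 5,7-dihydroxy-4H-chromen-4-one (5,7-dihydroxychromone)
Product: 15 5-hydroxy-7-(triisopropylsilyloxy)-4H-chromen-4-one
Conditions: i-Pr3SiCl (1.05 equiv), imidazole, DMF, 0 °C → rt
Reagents that add atoms: triisopropylsilyl chloride, CC(C)[Si](Cl)(C(C)C)C(C)C
Why: Selective silylation: the 7-OH is a free, acidic phenol while the 5-OH is held in a hydrogen bond to the C4 carbonyl and does not react.

Step 9
Reactants: 13 (2R,3R)-2-[3,5-dimethoxy-4-(triisopropylsilyloxy)phenyl]-5-methoxy-3-[(triisopropylsilyloxy)methyl]-2,3-dihydro-1,4-benzodioxine; 15 5-hydroxy-7-(triisopropylsilyloxy)-4H-chromen-4-one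
Product: 17 5-hydroxy-2-{(2R,3R)-2-[3,5-dimethoxy-4-(triisopropylsilyloxy)phenyl]-5-methoxy-3-[(triisopropylsilyloxy)methyl]-2,3-dihydro-1,4-benzodioxin-7-yl}-7-(triisopropylsilyloxy)-4H-chromen-4-one (tris-silyl ether of Palstatin), via aryl pinacol boronate 16 (not isolated)
Conditions: [Ir(OMe)(cod)]2 (2.5 mol %), 4,4'-di-tert-butyl-2,2'-bipyridine (5 mol %), B2pin2 (1.0 equiv), THF, 80 °C; volatiles removed; then 15 (1.5 equiv), Pd(OCOCF3)2 (10 mol %), 5-nitro-1,10-phenanthroline (20 mol %), O2 (1 atm), DMSO, 80 °C
Reagents that add atoms: none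
Why: A trivalent iridium tris(boryl) complex of the bipyridine cleaves the sterically most accessible aromatic C–H bond of 13 and gives boronate 16; after the solvent switch 16 transmetalates to phenanthroline-ligated divalent palladium, the aryl–palladium bond adds across C2=C3 of 15 with the aryl group at the β-carbon C2, the C3 palladium enolate reaches a syn hydrogen through its O-bound form, β-hydride elimination releases flavone 17, and O2 returns zerovalent palladium to the divalent state. The closest known reaction types are one-pot iridium C–H borylation/cross-coupling sequences and the oxidative boron-Heck arylation of chromones (or chromanones) to flavones with arylboronic acids or their pinacol esters. No ring is closed and no stereocentre is formed; the two dioxane stereocentres are remote from both reacting sites and the medium is free of base, so they should be retained. The step needs site selectivity in the borylation, secured by C7–H being the only aromatic C–H of 13 without an ortho substituent (the syringyl C–H bonds are flanked on both sides and the triisopropylsilyl groups have no aromatic C–H), and C2 over C3 selectivity in the insertion, secured by the polarisation of the vinylogous ester. Chemoselectivity toward palladium and O2 rests on the silyl ethers, which mask the primary alcohol and the two oxidisable phenols, while the 5-OH is deactivated by its hydrogen bond to the C4 carbonyl.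

Step 10
Reactants: 17 tris-silyl ether of Palstatin
Product: 18 Palstatin, 5,7-dihydroxy-2-[(2R,3R)-2-(4-hydroxy-3,5-dimethoxyphenyl)-3-(hydroxymethyl)-5-methoxy-2,3-dihydro-1,4-benzodioxin-7-yl]-4H-chromen-4-one
Conditions: Bu4NF (4 equiv), AcOH (4 equiv), THF, 0 °C → rt, under argon
Reagents that add atoms: none
Why: Fluoride-mediated desilylation: fluoride cleaves the two aryl and the one alkyl Si–O bonds, acetic acid keeps the phenoxides protonated, and should the dioxane open reversibly through the para-quinone methide of the freed syringyl phenol it recloses to the same, more stable trans isomer, so the (2R,3R) configuration is kept.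

**Compound list**

1 | methyl (2S)-2,3-dihydroxypropanoate | COC(=O)[C@@H](O)CO | starting material
2 | methyl (2S)-2-hydroxy-3-(triisopropylsilyloxy)propanoate | COC(=O)[C@@H](O)CO[Si](C(C)C)(C(C)C)C(C)C | intermediate
3 | 2-hydroxy-3-methoxybenzaldehyde (o-vanillin) | COc1cccc(C=O)c1O | starting material
4 | methyl (2R)-2-(2-formyl-6-methoxyphenoxy)-3-(triisopropylsilyloxy)propanoate | COC(=O)[C@H](Oc1c(OC)cccc1C=O)CO[Si](C(C)C)(C(C)C)C(C)C | intermediate
5 | methyl (2R)-2-[2-(formyloxy)-6-methoxyphenoxy]-3-(triisopropylsilyloxy)propanoate | COC(=O)[C@H](Oc1c(OC)cccc1OC=O)CO[Si](C(C)C)(C(C)C)C(C)C | intermediate (not isolated)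
6 | methyl (2R)-2-(2-hydroxy-6-methoxyphenoxy)-3-(triisopropylsilyloxy)propanoate | COC(=O)[C@H](Oc1c(OC)cccc1O)CO[Si](C(C)C)(C(C)C)C(C)C | intermediate (not isolated)
7 | (3R)-5-methoxy-3-[(triisopropylsilyloxy)methyl]-1,4-benzodioxin-2(3H)-one | O=C1Oc2cccc(OC)c2O[C@@H]1CO[Si](C(C)C)(C(C)C)C(C)C | intermediate
8 | (3R)-5-methoxy-3-[(triisopropylsilyloxy)methyl]-2,3-dihydro-1,4-benzodioxin-2-ol (both anomers) | OC1Oc2cccc(OC)c2O[C@@H]1CO[Si](C(C)C)(C(C)C)C(C)C | intermediate
9 | 4-bromo-2,6-dimethoxyphenol | COc1cc(Br)cc(OC)c1O | starting material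
10 | (4-bromo-2,6-dimethoxyphenoxy)triisopropylsilane | COc1cc(Br)cc(OC)c1O[Si](C(C)C)(C(C)C)C(C)C | intermediate
11 | [3,5-dimethoxy-4-(triisopropylsilyloxy)phenyl]magnesium bromide | COc1cc([Mg]Br)cc(OC)c1O[Si](C(C)C)(C(C)C)C(C)C | intermediate (not isolated)
12 | (2R)-1-[3,5-dimethoxy-4-(triisopropylsilyloxy)phenyl]-2-(2-hydroxy-6-methoxyphenoxy)-3-(triisopropylsilyloxy)propan-1-ol (both C1 epimers) | COc1cc(C(O)[C@@H](CO[Si](C(C)C)(C(C)C)C(C)C)Oc2c(O)cccc2OC)cc(OC)c1O[Si](C(C)C)(C(C)C)C(C)C | intermediate
13 | (2R,3R)-2-[3,5-dimethoxy-4-(triisopropylsilyloxy)phenyl]-5-methoxy-3-[(triisopropylsilyloxy)methyl]-2,3-dihydro-1,4-benzodioxine | COc1cc([C@H]2Oc3cccc(OC)c3O[C@@H]2CO[Si](C(C)C)(C(C)C)C(C)C)cc(OC)c1O[Si](C(C)C)(C(C)C)C(C)C | intermediate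
14 | 5,7-dihydroxy-4H-chromen-4-one | O=c1ccoc2cc(O)cc(O)c12 | starting material
15 | 5-hydroxy-7-(triisopropylsilyloxy)-4H-chromen-4-one | O=c1ccoc2cc(O[Si](C(C)C)(C(C)C)C(C)C)cc(O)c12 | intermediate
16 | 7-(4,4,5,5-tetramethyl-1,3,2-dioxaborolan-2-yl) derivative of 13 | COc1cc([C@H]2Oc3cc(B4OC(C)(C)C(C)(C)O4)cc(OC)c3O[C@@H]2CO[Si](C(C)C)(C(C)C)C(C)C)cc(OC)c1O[Si](C(C)C)(C(C)C)C(C)C | intermediate (not isolated)
17 | tris-silyl ether of Palstatin (name as in step 9) | COc1cc([C@H]2Oc3cc(-c4cc(=O)c5c(O)cc(O[Si](C(C)C)(C(C)C)C(C)C)cc5o4)cc(OC)c3O[C@@H]2CO[Si](C(C)C)(C(C)C)C(C)C)cc(OC)c1O[Si](C(C)C)(C(C)C)C(C)C | intermediate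
18 | Palstatin | COc1cc([C@H]2Oc3cc(-c4cc(=O)c5c(O)cc(O)cc5o4)cc(OC)c3O[C@@H]2CO)cc(OC)c1O | target

**Step count and risks**

Total steps: 10. Longest linear sequence: 8 (steps 1, 2, 3, 4, 6, 7, 9, 10).

Steps most likely to fail:

Step 9. What may go wrong: borylation may also occur at C8–H next to the ring oxygen. In the palladium stage the boronate may be lost by protodeboronation or oxidative homocoupling before it inserts, or the palladium enolate may be protonated so that the reaction stops at the flavanone level. Fallback: setting out from 13, boronate 16 is made as before but isolated and freed from isomers on silica. It is then added to 15 in a conjugate sense with a hydroxo complex of monovalent rhodium ([Rh(OH)(cod)]2, dioxane/H2O, 50 °C, no oxidant) to give the silyl-protected flavanone F1 (both epimers at the flavanone C2). F1 is dehydrogenated with catalytic I2 in DMSO at 100 °C, which brings the route back at 17; partial loss of silyl groups there is of no consequence because step 10 follows.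

Step 7. What may go wrong: the benzylic cation may lose the C3 proton (enol ether formation, which would also erase the C3 centre) or suffer a hydride shift instead of closing the ring, or the cis isomer may fail to equilibrate. Fallback: setting out from 12, only the aryl silyl ether is cleaved (Bu4NF, 1 equiv, THF, −20 °C) to give the free syringyl phenol F2. Me3SiBr in CH2Cl2 converts its benzylic alcohol into the benzylic bromide F3, and aqueous NaHCO3 then eliminates HBr to the para-quinone methide F4. The neighbouring phenol traps F4 reversibly to give the trans-benzodioxane phenol F5, and resilylation (i-Pr3SiCl, imidazole, DMF) returns to 13.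

Step 6. What may go wrong: the basic Grignard reagent may enolise the ring-opened α-aryloxy aldehyde, which would erode the configuration at the glycerate-derived centre, or it may eliminate silanolate. Fallback: setting out from 11, quenching with B(OMe)3 and aqueous work-up gives the arylboronic acid F6. F6 is added to lactol 8 by rhodium catalysis near neutrality at room temperature (Rh(acac)(coe)2, P(t-Bu)3, DME/H2O, rt), an arylboron addition to the aldehyde form that avoids a strong base, and the route is rejoined at 12.

Further compounds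

F1 | step 9 | 5-hydroxy-2-{(2R,3R)-2-[3,5-dimethoxy-4-(triisopropylsilyloxy)phenyl]-5-methoxy-3-[(triisopropylsilyloxy)methyl]-2,3-dihydro-1,4-benzodioxin-7-yl}-7-(triisopropylsilyloxy)chroman-4-one (both epimers at chromanone C2) | COc1cc([C@H]2Oc3cc(C4CC(=O)c5c(O)cc(O[Si](C(C)C)(C(C)C)C(C)C)cc5O4)cc(OC)c3O[C@@H]2CO[Si](C(C)C)(C(C)C)C(C)C)cc(OC)c1O[Si](C(C)C)(C(C)C)C(C)C
F2 | step 7 | (2R)-1-(4-hydroxy-3,5-dimethoxyphenyl)-2-(2-hydroxy-6-methoxyphenoxy)-3-(triisopropylsilyloxy)propan-1-ol (both C1 epimers) | COc1cc(C(O)[C@@H](CO[Si](C(C)C)(C(C)C)C(C)C)Oc2c(O)cccc2OC)cc(OC)c1O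
F3 | step 7 | 4-[(2R)-1-bromo-2-(2-hydroxy-6-methoxyphenoxy)-3-(triisopropylsilyloxy)propyl]-2,6-dimethoxyphenol (both C1 epimers) | COc1cc(C(Br)[C@@H](CO[Si](C(C)C)(C(C)C)C(C)C)Oc2c(O)cccc2OC)cc(OC)c1O
F4 | step 7 | 4-[(2S)-2-(2-hydroxy-6-methoxyphenoxy)-3-(triisopropylsilyloxy)propylidene]-2,6-dimethoxycyclohexa-2,5-dien-1-one (para-quinone methide) | COC1=CC(=C[C@@H](CO[Si](C(C)C)(C(C)C)C(C)C)Oc2c(O)cccc2OC)C=C(OC)C1=O
F5 | step 7 | 2,6-dimethoxy-4-{(2R,3R)-5-methoxy-3-[(triisopropylsilyloxy)methyl]-2,3-dihydro-1,4-benzodioxin-2-yl}phenol | COc1cc([C@H]2Oc3cccc(OC)c3O[C@@H]2CO[Si](C(C)C)(C(C)C)C(C)C)cc(OC)c1O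
F6 | step 6 | [3,5-dimethoxy-4-(triisopropylsilyloxy)phenyl]boronic acid | COc1cc(B(O)O)cc(OC)c1O[Si](C(C)C)(C(C)C)C(C)C
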